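Eta leaves J behind, 9.5% of the charge at 25.0 h, while delta leaves 0.1% at 40.0 h.

the same everywhere: X 0.0567 M; G 0.32 mM
- eta: J 0.063 M; the very flask that is asked about, followed so far
- delta: J 0.032 M; run made earlier
- flask: J 0.063 M

- eta (time / h: Z / %, J / %): 4.00: 88.7, 11.4; 8.00: 89.5, 10.0; 12.0: 90.9, 10.7; 15.0: 89.6, 9.1; 20.0: 90.5, 10.1; 25.0: 90.2, 9.5
- delta (time / h: Z / %, J / %): 2.50: 99.6, 0; 6.00: 100.1, 0; 12.0: 100.5, 0.6; 20.0: 100.4, 0.2; 25.0: 100.3, 0; 40.0: 100.2, 0.1

(readings scatter by 0.5 percentage points)

1. factor on the rate of making Z when 30% of the J are converted if X is charged twice over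
2. factor on the rate when 30% of the J are converted if G is charged at 3.0 mM instead

I follow the flask, which has eta's charge, by one quantity. At one X per J, the X in hand is the charge of X less what the conversion of J has used:

[X] = 0.0567 M − 30% × 0.063 M = 0.0378 M

That line gives the value at 30% conversion.

In the flask's first instants [X] is 0.0567 M and [J] is 0.063 M. Eta already reads 88.7% Z at its first sample, 4.00 h, so I read no orders from its samples.

In the middle, I charge X twice over. The X in hand at the same conversion becomes 0.0945 M. I assume a rate first order in [X], since no run varies X, and the factor is then not the charged one: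

0.0945 M / 0.0378 M = 2.50

No run varies G either. I guess first order there too, which gives 9.38.

At the end the X in hand reaches zero at 90.0% conversion, since X is the limiting reagent. That predicts 10.0% of J left, and eta reads 9.5%. In delta the X in hand at full conversion is still 0.0247 M, and Z reads 100.2% at 40.0 h.

The forecast gives 2 and 8, on the ground that “no orders can be read”, and stands below my 2.50 and 9.38.

The flask gives 2.51 and 9.45.

    J + X + G → G + Z (k = 3.50 × 10⁵ M⁻² h⁻¹)
    G ⇌ E (K = 3.90, k = 0.130 h⁻¹)

At 30% conversion in the flask, with my 0.0378 M, [J] at 0.04410 M and G at 99.1% of its charge, the first step runs at 0.185 M h⁻¹. In the flask, the half-life of J by that step, 0.22 h at 0.137 h, is shorter than the 4.24 h relaxation half-life of G and E, both ways together. At 50.0 h the flask holds X at 0% of its charge, J at 10.0% of its charge, and the catalyst as 20.4% G and 79.6% E.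

All runs were computed from invented constants; the scatter is artificial.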